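The route rests on cutting the nine-membered carbocycle back to a cis-fused hydrindane: in the target the C11=C19 exo-methylene lies 1,5 to the oxygenated C7 across C8–C10, the signature of a Grob fragmentation of the C7–C11 bond. The key step takes tricyclic lactone 15, whose cyclopentene (C7–C8=C9–C10–C11) and cyclohexane (C7, C6, C5, C4a, C11a, C11) share that bond and carry a C7 hydroxyl and a C11 tosyloxymethyl group, and in one operation delivers the C7 ketone, the exo-methylene, the Z-C8=C9 alkene and the nine-membered ring with the trans-lactone centres C4a/C11a intact. The precursor comes from an organocatalytic cyclohexenone, conjugate addition–allylation and ring-closing metathesis.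

Key step: step 11

Remark: xenicane numbering is used for every compound (C1 lactone OCH2, C3 lactone C=O, C4a/C11a ring fusion, C7 carbinol carbon, C11 the carbon bearing C19, C12–C15 side chain); threonate 20 and the (R)-prolinol catalyst are taken as commercial.

Step 1
Reactants: 1 methyl 4-oxobutanoate; 2 methyl vinyl ketone
Product: 3 methyl (3R)-3-formyl-6-oxoheptanoate
Conditions: (R)-α,α-diphenylprolinol TMS ether (5 mol %), ethyl 3,4-dihydroxybenzoate (20 mol %), neat, 4 °C
Reagents that add atoms: none
Why: Enamine-catalysed Michael addition of an aldehyde to an enone, in which the E-enamine of 1 is attacked on the face remote from the diphenyl(silyloxy)methyl group of the (R)-catalyst, which should set C4a as R.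

Step 2
Reactants: 3 methyl (3R)-3-formyl-6-oxoheptanoate
Product: 5 methyl 2-[(1R)-4-oxocyclohex-2-en-1-yl]acetate, via cyclic ketol 4 (not isolated)
Conditions: p-TsOH·H2O (10 mol %), toluene, 80 °C, 4 Å MS
Reagents that add atoms: none
Why: Acid-catalysed intramolecular aldol condensation of the methyl ketone onto the aldehyde (Robinson-type closure), which makes the six-membered enone irreversibly by dehydration and forms no new stereocentre.

Step 3
Reactants: 5 methyl 2-[(1R)-4-oxocyclohex-2-en-1-yl]acetate
Product: 6 methyl 2-[(1R)-3-(hydroxymethyl)-4-oxocyclohex-2-en-1-yl]acetate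
Conditions: 37 % aq. CH2O, DMAP (20 mol %), THF/H2O, rt
Reagents that add atoms: formaldehyde, C=O
Why: Morita–Baylis–Hillman hydroxymethylation of a cyclic enone, which places C19 on C11 at the alcohol oxidation level under mild conditions that leave C4a alone.

Step 4
Reactants: 6 methyl 2-[(1R)-3-(hydroxymethyl)-4-oxocyclohex-2-en-1-yl]acetate
Product: 7 methyl 2-[(1R)-3-(tert-butyldimethylsilyloxymethyl)-4-oxocyclohex-2-en-1-yl]acetate
Conditions: TBSCl, imidazole, CH2Cl2, 0 °C → rt
Reagents that add atoms: tert-butyldimethylsilyl chloride, CC(C)(C)[Si](C)(C)Cl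
Why: Routine silylation of a primary alcohol, giving a bulky, non-chelating ether that is a poor leaving group in the enolate of step 5.

Step 5
Reactants: 7 methyl 2-[(1R)-3-(tert-butyldimethylsilyloxymethyl)-4-oxocyclohex-2-en-1-yl]acetate
Product: 9 methyl 2-[(1R,2R,3S)-3-allyl-3-(tert-butyldimethylsilyloxymethyl)-2-(isopropoxydimethylsilylmethyl)-4-oxocyclohexyl]acetate, via magnesium enolate 8 (not isolated)
Conditions: (iPrO)Me2SiCH2MgCl, CuBr·SMe2 (10 mol %), THF, −78 → −40 °C; then allyl iodide, DMPU, −40 → 0 °C
Reagents that add atoms: (isopropoxydimethylsilyl)methylmagnesium chloride, CC(C)O[Si](C)(C)C[Mg]Cl; allyl iodide, C=CCI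
Why: Copper-catalysed conjugate addition of a hydroxymethyl-anion equivalent followed by enolate allylation, in which the nucleophile should add to C11a trans to the C4a side chain (usual outcome for 4-substituted cyclohexenones) and allyl iodide should then attack C11 anti to the new C11a substituent, fixing the quaternary centre.

Step 6
Reactants: 9 methyl 2-[(1R,2R,3S)-3-allyl-3-(tert-butyldimethylsilyloxymethyl)-2-(isopropoxydimethylsilylmethyl)-4-oxocyclohexyl]acetate
Product: 11 trans-fused keto lactone (4aR,11S,11aR) with C7 ketone and C11 bearing allyl plus CH2OTBS, via hydroxy ester 10 (not isolated)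
Conditions: 30 % H2O2, KF, KHCO3, THF/MeOH, rt; then PPTS (cat.), toluene, 50 °C
Reagents that add atoms: hydrogen peroxide, OO
Why: Tamao–Fleming oxidation turns the C–Si bond into C1–OH, and the resulting δ-hydroxy ester should lactonise by acid-catalysed transesterification to the trans-fused six-membered lactone because both ring substituents are equatorial.

Step 7
Reactants: 11 trans-fused keto lactone
Product: 12 C7 vinyl carbinol (4aR,7R,11S,11aR) with vinyl on C7 cis to allyl on C11
Conditions: vinylMgBr, CeCl3, THF, −78 °C
Reagents that add atoms: vinylmagnesium bromide, C=C[Mg]Br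
Why: Organocerium 1,2-addition, chemoselective for the ketone over the lactone at −78 °C, in which vinyl should enter axially on the face opposite the axial CH2OTBS group of C11 in the rigid trans-fused chair, placing the C7 hydroxyl equatorial.

Step 8
Reactants: 12 C7 vinyl carbinol
Product: 13 cis-hydrindenol lactone (4aR,7R,11S,11aR) with C8=C9 in the five-membered ring and CH2OTBS on C11
Conditions: Grubbs second-generation catalyst (5 mol %), CH2Cl2, 40 °C
Reagents that add atoms: none
Why: Ring-closing metathesis of a cis-disposed vinyl/allyl pair closes the cyclopentene and puts the alkene exactly at C8=C9 without touching any stereocentre.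

Step 9
Reactants: 13 cis-hydrindenol lactone silyl ether
Product: 14 cis-hydrindenol lactone diol (C7 tertiary OH and C19 primary OH)
Conditions: HF·pyridine, pyridine, THF, 0 °C → rt
Reagents that add atoms: none
Why: Buffered fluoride cleavage of a primary TBS ether, mild enough for the lactone and the tertiary allylic alcohol.

Step 10
Reactants: 14 cis-hydrindenol lactone diol
Product: 15 cis-hydrindenol lactone monotosylate (4aR,7R,11S,11aR) with C7 OH and C11 CH2OTs
Conditions: TsCl, Et3N, DMAP (cat.), CH2Cl2, 0 °C → rt
Reagents that add atoms: p-toluenesulfonyl chloride, Cc1ccc(cc1)S(=O)(=O)Cl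
Why: Selective sulfonylation of the primary C19 hydroxyl in the presence of the hindered tertiary C7 hydroxyl, the amine base being too weak to start the fragmentation and the neopentyl tosylate being inert to SN2 displacement.

Step 11
Reactants: 15 cis-hydrindenol lactone monotosylate
Product: 17 trans-fused lactone of the nine-membered Z-enone with C11 exo-methylene (4aR,11aR), via potassium alkoxide 16 (not isolated)
Conditions: KHMDS (1.05 equiv), THF, −78 → 0 °C; pH 7 buffer
Reagents that add atoms: none
Why: Deprotonation of the C7 hydroxyl gives alkoxide 16, whose oxygen lone pair forms C7=O while the C7–C11 σ-bond, antiperiplanar to C19–OTs after rotation of the exocyclic CH2OTs group, breaks and its electrons become C11=C19 as tosylate leaves (concerted Grob fragmentation of a 1,3-diol monosulfonate, the Wharton variant). No σ-bond is made: the nine-membered ring is not closed by cyclisation but appears when the bond shared by the five- and six-membered rings is cut, so two π-bonds (C7=O, C11=C19) replace one σ-bond and no medium-ring entropy is paid in a bond-forming event. No stereocentre is created; C7 and C11 become sp2, C4a and C11a are spectators, and the Z geometry of C8=C9 is inherited from the cyclopentene. The selectivity needed is chemoselectivity: fragmentation must outrun oxetane formation by O-alkylation, base-induced migration of the skipped C8=C9/C11=C19 diene into conjugation, and attack on the lactone. The substrate should secure this because the leaving group sits on a freely rotating carbon, so every conformer is aligned, whereas an oxetane would have to span the ring-fusion bond; and the single equivalent of hindered base is consumed by the hydroxyl, leaving only non-basic potassium tosylate once the enone exists.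

Step 12
Reactants: 17 nine-membered Z-enone lactone
Product: 18 tertiary allylic alcohol (4aR,7S,11aR) with C7 methyl carbinol and Z-C8=C9
Conditions: MeLi, CeCl3, THF, −78 °C
Reagents that add atoms: methyllithium, C[Li]
Why: Organocerium 1,2-addition to the enone carbonyl without conjugate addition, enolisation or lactone opening, in which methyl is expected to approach the outer face of the folded nine-membered ring, away from the lactone, giving the 7S carbinol.

Step 13
Reactants: 18 tertiary allylic alcohol
Product: 19 cis-8,9-epoxy alcohol (4aR,7S,8R,9R,11aR)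
Conditions: VO(acac)2 (5 mol %), t-BuOOH, CH2Cl2, 0 °C → rt
Reagents that add atoms: tert-butyl hydroperoxide, CC(C)(C)OO
Why: Vanadium-catalysed hydroxyl-directed epoxidation delivers oxygen to C8=C9 from the face of the C7 hydroxyl (the syn preference known for Z-cyclooctenols and Z-cyclononenols) and leaves the undirected C11=C19 alkene alone.

Step 14
Reactants: 20 methyl 3,4-O-isopropylidene-L-threonate
Product: 21 (1R)-1-[(4S)-2,2-dimethyl-1,3-dioxolan-4-yl]-2-methylpropane-1,2-diol
Conditions: MeMgBr (3.5 equiv), THF, 0 °C → rt
Reagents that add atoms: methylmagnesium bromide, C[Mg]Br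
Why: Double Grignard addition to the ester builds the C15 dimethyl carbinol, while C13 and C14 come unchanged from the chiral pool.

Step 15
Reactants: 21 acetonide diol
Product: 22 (1R)-1-[(4S)-2,2-dimethyl-1,3-dioxolan-4-yl]-2-hydroxy-2-methylpropyl methanesulfonate
Conditions: MsCl (1.1 equiv), Et3N, CH2Cl2, −20 °C
Reagents that add atoms: methanesulfonyl chloride, CS(=O)(=O)Cl
Why: Selective mesylation of the secondary C14 hydroxyl, the tertiary C15 hydroxyl being unreactive under these conditions.

Step 16
Reactants: 22 acetonide mesylate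
Product: 23 (2S,3R)-1,2,4-trihydroxy-4-methylpentan-3-yl methanesulfonate
Conditions: p-TsOH·H2O (cat.), MeOH, rt
Reagents that add atoms: none
Why: Acid-catalysed acetal exchange removes the acetonide at a stage where no acid-labile epoxide is yet present.

Step 17
Reactants: 23 triol mesylate
Product: 24 (2S,3R)-4-hydroxy-4-methyl-1,2-bis(triethylsilyloxy)pentan-3-yl methanesulfonate
Conditions: TESCl (2.2 equiv), imidazole, CH2Cl2, 0 °C
Reagents that add atoms: triethylsilyl chloride, CC[Si](CC)(CC)Cl
Why: Silylation of the primary and secondary hydroxyls, with the tertiary hydroxyl too hindered to react at 0 °C, so that only the C15 oxygen remains free to close the epoxide.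

Step 18
Reactants: 24 bis-TES mesylate
Product: 25 (2S)-2-[(1S)-1,2-bis(triethylsilyloxy)ethyl]-3,3-dimethyloxirane
Conditions: t-BuOK (1.1 equiv), THF, −20 °C
Reagents that add atoms: none
Why: Intramolecular Williamson etherification (3-exo-tet) in which the C15 alkoxide displaces the C14 mesylate with inversion, converting the threo chiral-pool array into the erythro 13-oxy-14,15-epoxide the target requires.

Step 19
Reactants: 25 bis-TES epoxide
Product: 26 (2R)-2-[(2S)-3,3-dimethyloxiran-2-yl]-2-(triethylsilyloxy)acetaldehyde
Conditions: (COCl)2, DMSO, CH2Cl2, −78 → −30 °C; then Et3N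
Reagents that add atoms: none
Why: Swern oxidation, which cleaves and oxidises a primary TES ether directly to the aldehyde while the secondary TES ether and the epoxide survive.

Step 20
Reactants: 19 cis-8,9-epoxy alcohol lactone; 26 side-chain aldehyde
Product: 28 β-hydroxy lactone (C4/C12 epimer mixture), via dilithio enolate 27 (not isolated)
Conditions: LDA (2.1 equiv), THF, −78 °C; then 26; sat. NH4Cl
Reagents that add atoms: none
Why: Lithium-enolate aldol addition of the lactone (the C7 alkoxide is carried as a spectator) forms the C4–C12 bond, and the uncontrolled centres at C4 and C12 are both erased in step 21.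

Step 21
Reactants: 28 β-hydroxy lactone
Product: 30 13-O-TES ether of the target with the E-alkylidene lactone, via C12 mesylate 29 (not isolated)
Conditions: MsCl, Et3N, CH2Cl2, 0 °C; then DBU, rt
Reagents that add atoms: none
Why: Mesylation of the secondary C12 hydroxyl and E1cB elimination through the lactone enolate should give the more stable E-alkylidene lactone, with C13 trans to the carbonyl, from either aldol epimer.

Step 22
Reactants: 30 13-O-TES ether
Product: 31 target CNP0147265.1 (4aS,7S,8R,9R,11aR,13S,14S; E-alkylidene)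
Conditions: TBAF, AcOH (1:1), THF, 0 °C
Reagents that add atoms: none
Why: Buffered fluoride desilylation frees the C13 hydroxyl without generating an alkoxide that could open either epoxide by Payne rearrangement.

Compound list
1 | methyl 4-oxobutanoate | COC(=O)CCC=O | starting material
2 | methyl vinyl ketone | CC(=O)C=C | starting material
3 | methyl (3R)-3-formyl-6-oxoheptanoate | CC(=O)CC[C@@H](C=O)CC(=O)OC | intermediate
4 | methyl 2-[(1R)-2-hydroxy-4-oxocyclohexyl]acetate (ketol, carbinol epimers) | O=C1CC(O)[C@@H](CC(=O)OC)CC1 | intermediate (not isolated)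
5 | methyl 2-[(1R)-4-oxocyclohex-2-en-1-yl]acetate | O=C1C=C[C@@H](CC(=O)OC)CC1 | intermediate
6 | methyl 2-[(1R)-3-(hydroxymethyl)-4-oxocyclohex-2-en-1-yl]acetate | O=C1C(CO)=C[C@@H](CC(=O)OC)CC1 | intermediate
7 | methyl 2-[(1R)-3-(tert-butyldimethylsilyloxymethyl)-4-oxocyclohex-2-en-1-yl]acetate | O=C1C(CO[Si](C)(C)C(C)(C)C)=C[C@@H](CC(=O)OC)CC1 | intermediate
8 | chloromagnesium enolate of 9 before allylation (C7–O–MgCl, C7=C11) | Cl[Mg]OC1=C(CO[Si](C)(C)C(C)(C)C)[C@H](C[Si](C)(C)OC(C)C)[C@@H](CC(=O)OC)CC1 | intermediate (not isolated)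
9 | methyl 2-[(1R,2R,3S)-3-allyl-3-(tert-butyldimethylsilyloxymethyl)-2-(isopropoxydimethylsilylmethyl)-4-oxocyclohexyl]acetate | O=C1CC[C@H](CC(=O)OC)[C@@H](C[Si](C)(C)OC(C)C)[C@@]1(CC=C)CO[Si](C)(C)C(C)(C)C | intermediate
10 | methyl 2-[(1R,2R,3S)-3-allyl-3-(tert-butyldimethylsilyloxymethyl)-2-(hydroxymethyl)-4-oxocyclohexyl]acetate | O=C1CC[C@H](CC(=O)OC)[C@@H](CO)[C@@]1(CC=C)CO[Si](C)(C)C(C)(C)C | intermediate (not isolated)
11 | trans-fused keto δ-lactone (4aR,11S,11aR): C7 ketone, C11 with allyl and CH2OTBS (CH2OTBS cis to C1) | O=C1CC[C@@H]2CC(=O)OC[C@H]2[C@@]1(CC=C)CO[Si](C)(C)C(C)(C)C | intermediate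
12 | C7 vinyl carbinol (4aR,7R,11S,11aR): vinyl cis to allyl, OH cis to CH2OTBS | C=C[C@]1(O)CC[C@@H]2CC(=O)OC[C@H]2[C@@]1(CC=C)CO[Si](C)(C)C(C)(C)C | intermediate
13 | cis-hydrindenol lactone (4aR,7R,11S,11aR), C11 CH2OTBS | CC(C)(C)[Si](C)(C)OC[C@@]12CC=C[C@]1(O)CC[C@@H]3CC(=O)OC[C@@H]23 | intermediate
14 | cis-hydrindenol lactone diol (4aR,7R,11S,11aR), C11 CH2OH | OC[C@@]12CC=C[C@]1(O)CC[C@@H]3CC(=O)OC[C@@H]23 | intermediate
15 | cis-hydrindenol lactone monotosylate (4aR,7R,11S,11aR), C7 OH and C11 CH2OTs | Cc1ccc(cc1)S(=O)(=O)OC[C@@]12CC=C[C@]1(O)CC[C@@H]3CC(=O)OC[C@@H]23 | intermediate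
16 | potassium C7 alkoxide of 15 | Cc1ccc(cc1)S(=O)(=O)OC[C@@]12CC=C[C@]1([O-])CC[C@@H]3CC(=O)OC[C@@H]23.[K+] | intermediate (not isolated)
17 | (4aR,11aR) trans-fused lactone of the nine-membered Z-enone (C7=O, Z-C8=C9, C11=C19) | C=C1C/C=C\C(=O)CC[C@@H]2CC(=O)OC[C@@H]12 | intermediate
18 | (4aR,7S,11aR) C7 methyl carbinol of 17 | C=C1C/C=C\[C@@](C)(O)CC[C@@H]2CC(=O)OC[C@@H]12 | intermediate
19 | (4aR,7S,8R,9R,11aR) cis-8,9-epoxy alcohol, epoxide syn to C7 OH | C=C1C[C@H]2O[C@H]2[C@@](C)(O)CC[C@@H]2CC(=O)OC[C@@H]12 | intermediate
20 | methyl 3,4-O-isopropylidene-L-threonate [methyl (2R)-2-[(4S)-2,2-dimethyl-1,3-dioxolan-4-yl]-2-hydroxyacetate] | CC1(C)OC[C@H](O1)[C@@H](O)C(=O)OC | starting material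
21 | (1R)-1-[(4S)-2,2-dimethyl-1,3-dioxolan-4-yl]-2-methylpropane-1,2-diol | CC1(C)OC[C@H](O1)[C@@H](O)C(C)(C)O | intermediate
22 | (1R)-1-[(4S)-2,2-dimethyl-1,3-dioxolan-4-yl]-2-hydroxy-2-methylpropyl methanesulfonate | CC1(C)OC[C@H](O1)[C@@H](OS(C)(=O)=O)C(C)(C)O | intermediate
23 | (2S,3R)-1,2,4-trihydroxy-4-methylpentan-3-yl methanesulfonate | OC[C@H](O)[C@@H](OS(C)(=O)=O)C(C)(C)O | intermediate
24 | (2S,3R)-4-hydroxy-4-methyl-1,2-bis(triethylsilyloxy)pentan-3-yl methanesulfonate | CC[Si](CC)(CC)OC[C@H](O[Si](CC)(CC)CC)[C@@H](OS(C)(=O)=O)C(C)(C)O | intermediate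
25 | (2S)-2-[(1S)-1,2-bis(triethylsilyloxy)ethyl]-3,3-dimethyloxirane | CC[Si](CC)(CC)OC[C@H](O[Si](CC)(CC)CC)[C@@H]1OC1(C)C | intermediate
26 | (2R)-2-[(2S)-3,3-dimethyloxiran-2-yl]-2-(triethylsilyloxy)acetaldehyde | O=C[C@H](O[Si](CC)(CC)CC)[C@@H]1OC1(C)C | intermediate
27 | dilithio species of 19 (C7 alkoxide, lactone enolate) | C=C1C[C@H]2O[C@H]2[C@@](C)(O[Li])CC[C@@H]2C=C(O[Li])OC[C@@H]12 | intermediate (not isolated)
28 | aldol adduct: 19 carrying at C4 the CH(OH)–CH(OTES)–(dimethyloxiranyl) chain, C4/C12 epimers | C=C1C[C@H]2O[C@H]2[C@@](C)(O)CC[C@@H]2C(C(O)[C@H](O[Si](CC)(CC)CC)[C@@H]3OC3(C)C)C(=O)OC[C@@H]12 | intermediate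
29 | C12 mesylate of 28 | C=C1C[C@H]2O[C@H]2[C@@](C)(O)CC[C@@H]2C(C(OS(C)(=O)=O)[C@H](O[Si](CC)(CC)CC)[C@@H]3OC3(C)C)C(=O)OC[C@@H]12 | intermediate (not isolated)
30 | 13-O-triethylsilyl ether of the target (E-alkylidene lactone) | C=C1C[C@H]2O[C@H]2[C@@](C)(O)CC[C@@H]2/C(=C\[C@H](O[Si](CC)(CC)CC)[C@@H]3OC3(C)C)C(=O)OC[C@@H]12 | intermediate
31 | CNP0147265.1 (4aS,7S,8R,9R,11aR,13S,14S; E) | C=C1C[C@H]2O[C@H]2[C@@](C)(O)CC[C@@H]2/C(=C\[C@H](O)[C@@H]3OC3(C)C)C(=O)OC[C@@H]12 | target

Total steps: 22. Longest linear sequence: 16 (steps 1–13 and 20–22); the side-chain aldehyde takes steps 14–19.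

Steps most likely to fail

1. Step 11 (key step). The alkoxide may alkylate on oxygen to give an oxetane instead of cleaving C7–C11, or the skipped diene of the product may drift into conjugation while base is still present. The fallback leaves the anionic manifold. It sets out from diol 14: Appel-type iodination (PPh3, I2, imidazole, toluene, 80 °C) of the primary C19 hydroxyl gives the neopentyl iodide of the cis-hydrindenol lactone F1. Hypoiodite conditions (PhI(OAc)2, I2, hν, CH2Cl2/cyclohexane) then generate the C7 alkoxy radical; β-scission of C7–C11 gives the tertiary C11 radical, which expels the β-iodine atom to form C11=C19 under neutral conditions. This returns to the route at 17.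

2. Step 5. The enolate may lose silanolate by β-elimination before it is alkylated, or the tetrasubstituted magnesium enolate may alkylate too slowly. The fallback separates the two events and avoids a long-lived basic enolate. It sets out from 7: the same copper-catalysed Grignard addition run with TMSCl gives the trimethylsilyl enol ether of the conjugate adduct F2, which is isolated. Tsuji allylation (allyl methyl carbonate, Pd2(dba)3, dppe, THF, rt) then brings in the allyl group as a π-allylpalladium electrophile on the face anti to the C11a substituent. This returns to the route at 9.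

3. Step 12. Facial selectivity in the methyl addition to the flexible nine-membered enone may be poor, giving the C7 epimer, and enolisation may compete. The fallback reverses the order so that C7 is controlled by a neighbouring group instead of a remote one. It sets out from 17: nucleophilic (Weitz–Scheffer) epoxidation with t-BuOOH/DBU in THF at 0 °C gives the cis-8,9-epoxy ketone F3. Methyl addition (MeTi(OiPr)3 or MeMgBr, −78 °C) should then occur anti to the oxirane oxygen, so that hydroxyl and epoxide end up cis. This returns to the route at 19.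

Further compounds
F1 | step 11 | cis-hydrindenol lactone with C7 OH and C11 CH2I (4aR,7R,11R,11aR) | IC[C@@]12CC=C[C@]1(O)CC[C@@H]3CC(=O)OC[C@@H]23
F2 | step 5 | trimethylsilyl enol ether (C7–OTMS, C7=C11) of the conjugate adduct of 7 | C[Si](C)(C)OC1=C(CO[Si](C)(C)C(C)(C)C)[C@H](C[Si](C)(C)OC(C)C)[C@@H](CC(=O)OC)CC1
F3 | step 12 | cis-8,9-epoxy ketone of 17 (4aR,8R,9R,11aR) | C=C1C[C@H]2O[C@H]2C(=O)CC[C@@H]2CC(=O)OC[C@@H]12
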